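The side chain is cut between C3′, the acetoxy carbon beside the isopropenyl group, and C4′, the adjoining CH2. C3′ is treated as the carbonyl carbon of methacrolein and C4′ as the terminal carbon of a vinyl group on the tertiary carbinol C6′ that sits on C1 of ring A (the cyclopentane) of the trans-hydroazulenone. In one flask the vinyl group is hydroborated, exchanged to an alkylzinc and added to methacrolein under a chiral titanium catalyst, which sets C3′ as S, and the alkoxide is acetylated. The precursor is a bis-silylated bicyclic vinyl carbinol with the ring B enone masked as an allylic silyl ether.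

Key step: step 12

Remark: ring atoms are numbered as in azulene (ring A = C1, C2, C3, C3a, C8a; ring B = C3a, C4 to C8, C8a) and the side chain as hept-1-ene (C1′ to C7′). Ring carbon C5 carries its oxygen in either configuration from step 4 to step 13 (both epimers are carried on and converge in step 14), so it is written without configuration.

Step 1
Reactants: 1 diallyl adipate
Product: 3 allyl 1-methyl-2-oxocyclopentane-1-carboxylate (racemic), via sodium enolate 2 (not isolated)
Conditions: NaH, THF, reflux; then MeI, rt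
Reagents that add atoms: iodomethane CI
Why: Dieckmann condensation gives the stabilised sodium enolate of the β-keto ester, which is C-methylated in the same flask; the quaternary carbon forms racemic and its configuration is set in step 2.

Step 2
Reactants: 3 allyl 1-methyl-2-oxocyclopentane-1-carboxylate (racemic)
Product: 4 (R)-2-allyl-2-methylcyclopentan-1-one
Conditions: Pd2(dba)3 (2.5 mol %), (R)-t-BuPHOX [(R)-4-tert-butyl-2-(2-diphenylphosphinophenyl)-4,5-dihydrooxazole] (6 mol %), THF, 25 °C
Reagents that add atoms: none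
Why: Decarboxylative asymmetric allylic alkylation (enantioselective Tsuji allylation): ionisation by zerovalent palladium and loss of CO2 turn both enantiomers of 3 into the same π-allylpalladium enolate, and C–C bond formation within the chiral phosphinooxazoline complex sets the quaternary stereocenter (later C3a), the (R)-ligand being expected to give the R ketone by analogy with the (S)-ligand/(S)-ketone pairing of the cyclohexanone series.

Step 3
Reactants: 4 (R)-2-allyl-2-methylcyclopentan-1-one
Product: 5 (R)-2-(1-methyl-2-oxocyclopentyl)acetaldehyde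
Conditions: O3, CH2Cl2, −78 °C; then Me2S, −78 °C to rt
Reagents that add atoms: ozone [O-][O+]=O
Why: Ozonolysis with reductive work-up cleaves the only C=C bond to the aldehyde and leaves the ketone and the quaternary stereocenter untouched.

Step 4
Reactants: 5 (R)-2-(1-methyl-2-oxocyclopentyl)acetaldehyde
Product: 7 (2R)-2-[2-(tert-butyldimethylsilyloxy)-3-methylbut-3-en-1-yl]-2-methylcyclopentan-1-one (both epimers at the silyloxy carbon), via bromomagnesium alkoxide 6 (not isolated)
Conditions: isopropenylmagnesium bromide (1.05 equiv), THF, −78 °C; then TBSOTf, 2,6-lutidine, −78 to 0 °C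
Reagents that add atoms: isopropenylmagnesium bromide CC(=C)[Mg]Br; tert-butyldimethylsilyl trifluoromethanesulfonate CC(C)(C)[Si](C)(C)OS(=O)(=O)C(F)(F)F
Why: Chemoselective Grignard 1,2-addition to the aldehyde, which is far more electrophilic than the α-quaternary ketone, followed by O-silylation of the magnesium alkoxide in the flask (which also forestalls hemiketal formation); the new carbinol carbon (later C5) forms without control and is written as both epimers because it ends as the ketone.

Step 5
Reactants: 7 (2R)-2-[2-(tert-butyldimethylsilyloxy)-3-methylbut-3-en-1-yl]-2-methylcyclopentan-1-one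
Product: 10 (2E,5R)-5-[2-(tert-butyldimethylsilyloxy)-3-methylbut-3-en-1-yl]-2-ethylidene-5-methylcyclopentan-1-one, via lithium aldolate 8 (not isolated), via aldol mesylate 9 (not isolated)
Conditions: LiN(iPr)2, THF, −78 °C; CH3CHO; MsCl, −78 to 0 °C; then DBU, rt
Reagents that add atoms: acetaldehyde CC=O
Why: Directed aldol condensation: the only enolisable position (later C1) is deprotonated, the aldolate is mesylated and eliminated by an E1cB pathway to the thermodynamically favoured E-ethylidene ketone.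

Step 6
Reactants: 10 (2E,5R)-5-[2-(tert-butyldimethylsilyloxy)-3-methylbut-3-en-1-yl]-2-ethylidene-5-methylcyclopentan-1-one
Product: 11 (2E,5R)-1-allyl-5-[2-(tert-butyldimethylsilyloxy)-3-methylbut-3-en-1-yl]-2-ethylidene-5-methylcyclopentan-1-ol (both C1 epimers)
Conditions: allylmagnesium bromide, THF, −78 °C; then H2O
Reagents that add atoms: allylmagnesium bromide C=CC[Mg]Br
Why: Grignard 1,2-addition of the allyl reagent, which adds to hindered enone carbonyl groups through a six-membered transition state; the configuration of the new carbinol carbon does not matter because this carbon becomes sp2 in step 7.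

Step 7
Reactants: 11 (2E,5R)-1-allyl-5-[2-(tert-butyldimethylsilyloxy)-3-methylbut-3-en-1-yl]-2-ethylidene-5-methylcyclopentan-1-ol
Product: 12 1-[(3R)-2-allyl-3-[2-(tert-butyldimethylsilyloxy)-3-methylbut-3-en-1-yl]-3-methylcyclopent-1-en-1-yl]ethan-1-one
Conditions: pyridinium chlorochromate [C5H5NH][CrO3Cl], 4 Å molecular sieves, CH2Cl2, rt
Reagents that add atoms: none
Why: Babler–Dauben oxidative transposition: the chromate ester of the tertiary allylic alcohol undergoes a [3,3] shift to the secondary allylic chromate, which is oxidised to the methyl ketone, so the acetyl group ends on C1 and the tetrasubstituted double bond at C1=C8a.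

Step 8
Reactants: 12 1-[(3R)-2-allyl-3-[2-(tert-butyldimethylsilyloxy)-3-methylbut-3-en-1-yl]-3-methylcyclopent-1-en-1-yl]ethan-1-one
Product: 13 1-[(3aR)-5-(tert-butyldimethylsilyloxy)-3a,6-dimethyl-2,3,3a,4,5,8-hexahydroazulen-1-yl]ethan-1-one
Conditions: second-generation Grubbs catalyst (5 mol %), 1,4-benzoquinone (10 mol %), toluene (2 mM), 80 °C
Reagents that add atoms: none
Why: Ring-closing metathesis starts at the allyl group and closes the seven-membered ring B onto the 1,1-disubstituted olefin, forming the trisubstituted C6=C7 bond, while the tetrasubstituted enone is inert to the catalyst.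

Step 9
Reactants: 13 1-[(3aR)-5-(tert-butyldimethylsilyloxy)-3a,6-dimethyl-2,3,3a,4,5,8-hexahydroazulen-1-yl]ethan-1-one
Product: 15 1-[(1S,3aR,8aS)-5-(tert-butyldimethylsilyloxy)-3a,6-dimethyl-1,2,3,3a,4,5,8,8a-octahydroazulen-1-yl]ethan-1-one, via lithium enolate 14 (not isolated)
Conditions: Li, NH3 (l)/THF, t-BuOH (1 equiv), −78 °C; then isoprene; solid NH4Cl
Reagents that add atoms: none
Why: Dissolving-metal conjugate reduction of the enone: the C8a carbanion is protonated on the face opposite the angular methyl group (trans ring fusion, C8a S) and the exocyclic lithium enolate is then protonated kinetically at C1 on the same face, anti to the C8 branch and to the 1,3-related angular methyl group, which places the acetyl group cis to the angular methyl group (C1 S); the isolated C6=C7 bond and the silyl ether are not reduced.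

Step 10
Reactants: 15 1-[(1S,3aR,8aS)-5-(tert-butyldimethylsilyloxy)-3a,6-dimethyl-1,2,3,3a,4,5,8,8a-octahydroazulen-1-yl]ethan-1-one
Product: 16 (2S)-2-[(1S,3aR,8aS)-5-(tert-butyldimethylsilyloxy)-3a,6-dimethyl-1,2,3,3a,4,5,8,8a-octahydroazulen-1-yl]but-3-en-2-ol
Conditions: vinylmagnesium bromide, anhydrous CeCl3, THF, −78 °C; then H2O
Reagents that add atoms: vinylmagnesium bromide C=C[Mg]Br
Why: Cerium-mediated Grignard 1,2-addition under Felkin–Anh control with C8a as the large substituent on C1 (the sense known from additions to 20-oxo steroids) should give the S tertiary alcohol, and CeCl3 suppresses enolisation and thereby epimerisation at C1.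

Step 11
Reactants: 16 (2S)-2-[(1S,3aR,8aS)-5-(tert-butyldimethylsilyloxy)-3a,6-dimethyl-1,2,3,3a,4,5,8,8a-octahydroazulen-1-yl]but-3-en-2-ol
Product: 17 tert-butyl{[(1S,3aR,8aS)-3a,6-dimethyl-1-[(2S)-2-(triethylsilyloxy)but-3-en-2-yl]-1,2,3,3a,4,5,8,8a-octahydroazulen-5-yl]oxy}dimethylsilane
Conditions: TESOTf, 2,6-lutidine, CH2Cl2, −78 to 0 °C
Reagents that add atoms: triethylsilyl trifluoromethanesulfonate CC[Si](CC)(CC)OS(=O)(=O)C(F)(F)F
Why: O-Silylation with the silyl triflate protects the hindered tertiary alcohol, which would otherwise quench the borane and the zinc reagent of step 12.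

Step 12
Reactants: 17 tert-butyl{[(1S,3aR,8aS)-3a,6-dimethyl-1-[(2S)-2-(triethylsilyloxy)but-3-en-2-yl]-1,2,3,3a,4,5,8,8a-octahydroazulen-5-yl]oxy}dimethylsilane; 18 methacrolein
Product: 22 (3S,6S)-6-[(1S,3aR,8aS)-5-(tert-butyldimethylsilyloxy)-3a,6-dimethyl-1,2,3,3a,4,5,8,8a-octahydroazulen-1-yl]-2-methyl-6-(triethylsilyloxy)hept-1-en-3-yl acetate, via alkyldiethylborane 19 (not isolated), via mixed alkylzinc 20 (not isolated), via zinc alkoxide 21 (not isolated)
Conditions: Et2BH (from BH3·SMe2 and Et3B), Et2O, 0 °C to rt; Et2Zn, 0 °C, then volatiles removed in vacuo; Zn(CH2SiMe3)2, toluene; Ti(OiPr)4, (1R,2R)-1,2-bis(trifluoromethanesulfonamido)cyclohexane (8 mol %), 18, −20 °C; then Ac2O, rt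
Reagents that add atoms: acetic anhydride CC(=O)OC(C)=O
Why: Et2BH adds anti-Markovnikov to the only monosubstituted olefin, boron–zinc exchange and comproportionation with Zn(CH2SiMe3)2 give a mixed dialkylzinc that transfers only its functionalised alkyl group, and this group adds to the carbonyl carbon of methacrolein within the chiral titanium bis(sulfonamide) complex to form the C3′–C4′ bond. The closest known reaction type is the titanium-catalysed enantioselective 1,2-addition to aldehydes of functionalised dialkylzincs made by hydroboration and boron–zinc exchange, for which α-substituted enals are among the best substrates. No ring is closed. The new stereocenter C3′ is set by the catalyst alone: the (1R,2R)-ligand directs the alkyl group to the Si face of the aldehyde, which corresponds to the S carbinol here, and the distant stereocenters of the zinc reagent should not interfere. The step needs chemoselective hydroboration of the vinyl group in the presence of the trisubstituted C6=C7 bond, secured by the large rate difference between mono- and trisubstituted olefins towards Et2BH, and 1,2- instead of 1,4-addition, secured by the copper-free, Lewis-acid-mediated zinc chemistry. Acetic anhydride acylates the zinc alkoxide in the flask, so the allylic acetate of the target is obtained without a separate step.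

Step 13
Reactants: 22 (3S,6S)-6-[(1S,3aR,8aS)-5-(tert-butyldimethylsilyloxy)-3a,6-dimethyl-1,2,3,3a,4,5,8,8a-octahydroazulen-1-yl]-2-methyl-6-(triethylsilyloxy)hept-1-en-3-yl acetate
Product: 23 (3S,6S)-6-hydroxy-6-[(1S,3aR,8aS)-5-hydroxy-3a,6-dimethyl-1,2,3,3a,4,5,8,8a-octahydroazulen-1-yl]-2-methylhept-1-en-3-yl acetate
Conditions: HF·pyridine, pyridine, THF, 0 °C to rt
Reagents that add atoms: none
Why: Fluoride-mediated desilylation cleaves the triethylsilyl and the tert-butyldimethylsilyl ether, and the pyridine-buffered medium leaves the allylic acetate and the tertiary alcohol intact.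

Step 14
Reactants: 23 (3S,6S)-6-hydroxy-6-[(1S,3aR,8aS)-5-hydroxy-3a,6-dimethyl-1,2,3,3a,4,5,8,8a-octahydroazulen-1-yl]-2-methylhept-1-en-3-yl acetate
Product: 24 (3S,6S)-6-hydroxy-6-[(1S,3aR,8aS)-3a,6-dimethyl-5-oxo-1,2,3,3a,4,5,8,8a-octahydroazulen-1-yl]-2-methylhept-1-en-3-yl acetate (CNP0193642.1)
Conditions: MnO2 (activated), CH2Cl2, rt
Reagents that add atoms: none
Why: Selective oxidation of the allylic secondary alcohol (both C5 epimers) with MnO2 gives the ring B enone, while the tertiary alcohol and the acetate cannot be oxidised.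

Compound list
1 | diallyl adipate (diallyl hexanedioate) | C=CCOC(=O)CCCCC(=O)OCC=C | starting material
2 | sodium enolate of allyl 2-oxocyclopentane-1-carboxylate | [Na+].[O-]C1=C(C(=O)OCC=C)CCC1 | intermediate
3 | allyl 1-methyl-2-oxocyclopentane-1-carboxylate (racemic) | CC1(C(=O)OCC=C)CCCC1=O | intermediate
4 | (R)-2-allyl-2-methylcyclopentan-1-one | C1CC[C@](C)(CC=C)C1=O | intermediate
5 | (R)-2-(1-methyl-2-oxocyclopentyl)acetaldehyde | C1CC[C@](C)(CC=O)C1=O | intermediate
6 | bromomagnesium alkoxide of (2R)-2-(2-hydroxy-3-methylbut-3-en-1-yl)-2-methylcyclopentan-1-one (both carbinol epimers) | C1CC[C@](C)(CC(O[Mg]Br)C(C)=C)C1=O | intermediate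
7 | (2R)-2-[2-(tert-butyldimethylsilyloxy)-3-methylbut-3-en-1-yl]-2-methylcyclopentan-1-one (both epimers at the silyloxy carbon) | C1CC[C@](C)(CC(O[Si](C)(C)C(C)(C)C)C(C)=C)C1=O | intermediate
8 | lithium aldolate of 7 with acetaldehyde (lithium alkoxide of the 2-(1-hydroxyethyl) ketone, diastereomer mixture) | CC([O-])C1CC[C@](C)(CC(O[Si](C)(C)C(C)(C)C)C(C)=C)C1=O.[Li+] | intermediate
9 | 1-{(3R)-3-[2-(tert-butyldimethylsilyloxy)-3-methylbut-3-en-1-yl]-3-methyl-2-oxocyclopentyl}ethyl methanesulfonate (diastereomer mixture) | CC(OS(C)(=O)=O)C1CC[C@](C)(CC(O[Si](C)(C)C(C)(C)C)C(C)=C)C1=O | intermediate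
10 | (2E,5R)-5-[2-(tert-butyldimethylsilyloxy)-3-methylbut-3-en-1-yl]-2-ethylidene-5-methylcyclopentan-1-one | C/C=C1\CC[C@](C)(CC(O[Si](C)(C)C(C)(C)C)C(C)=C)C1=O | intermediate
11 | (2E,5R)-1-allyl-5-[2-(tert-butyldimethylsilyloxy)-3-methylbut-3-en-1-yl]-2-ethylidene-5-methylcyclopentan-1-ol (both C1 epimers) | C/C=C1\CC[C@](C)(CC(O[Si](C)(C)C(C)(C)C)C(C)=C)C1(O)CC=C | intermediate
12 | 1-[(3R)-2-allyl-3-[2-(tert-butyldimethylsilyloxy)-3-methylbut-3-en-1-yl]-3-methylcyclopent-1-en-1-yl]ethan-1-one | CC(=O)C1=C(CC=C)[C@@](C)(CC(O[Si](C)(C)C(C)(C)C)C(C)=C)CC1 | intermediate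
13 | 1-[(3aR)-5-(tert-butyldimethylsilyloxy)-3a,6-dimethyl-2,3,3a,4,5,8-hexahydroazulen-1-yl]ethan-1-one | CC(=O)C1=C2CC=C(C)C(O[Si](C)(C)C(C)(C)C)C[C@@]2(C)CC1 | intermediate
14 | lithium enolate of 15 (exocyclic C1=C enolate, C8a R) | CC([O-])=C1CC[C@]2(C)CC(O[Si](C)(C)C(C)(C)C)C(C)=CC[C@@H]12.[Li+] | intermediate
15 | 1-[(1S,3aR,8aS)-5-(tert-butyldimethylsilyloxy)-3a,6-dimethyl-1,2,3,3a,4,5,8,8a-octahydroazulen-1-yl]ethan-1-one | CC(=O)[C@H]1CC[C@]2(C)CC(O[Si](C)(C)C(C)(C)C)C(C)=CC[C@@H]12 | intermediate
16 | (2S)-2-[(1S,3aR,8aS)-5-(tert-butyldimethylsilyloxy)-3a,6-dimethyl-1,2,3,3a,4,5,8,8a-octahydroazulen-1-yl]but-3-en-2-ol | C=C[C@](C)(O)[C@H]1CC[C@]2(C)CC(O[Si](C)(C)C(C)(C)C)C(C)=CC[C@@H]12 | intermediate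
17 | tert-butyl{[(1S,3aR,8aS)-3a,6-dimethyl-1-[(2S)-2-(triethylsilyloxy)but-3-en-2-yl]-1,2,3,3a,4,5,8,8a-octahydroazulen-5-yl]oxy}dimethylsilane | C=C[C@](C)(O[Si](CC)(CC)CC)[C@H]1CC[C@]2(C)CC(O[Si](C)(C)C(C)(C)C)C(C)=CC[C@@H]12 | intermediate
18 | methacrolein (2-methylprop-2-enal) | CC(=C)C=O | starting material
19 | alkyldiethylborane from 17 (diethylboryl group on the former terminal vinyl carbon, C4′) | CCB(CC)CC[C@](C)(O[Si](CC)(CC)CC)[C@H]1CC[C@]2(C)CC(O[Si](C)(C)C(C)(C)C)C(C)=CC[C@@H]12 | intermediate
20 | mixed alkyl(trimethylsilylmethyl)zinc from 19 | C[Si](C)(C)C[Zn]CC[C@](C)(O[Si](CC)(CC)CC)[C@H]1CC[C@]2(C)CC(O[Si](C)(C)C(C)(C)C)C(C)=CC[C@@H]12 | intermediate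
21 | (trimethylsilylmethyl)zinc alkoxide of the (3S)-allylic alcohol | C=C(C)[C@H](CC[C@](C)(O[Si](CC)(CC)CC)[C@H]1CC[C@]2(C)CC(O[Si](C)(C)C(C)(C)C)C(C)=CC[C@@H]12)O[Zn]C[Si](C)(C)C | intermediate
22 | (3S,6S)-6-[(1S,3aR,8aS)-5-(tert-butyldimethylsilyloxy)-3a,6-dimethyl-1,2,3,3a,4,5,8,8a-octahydroazulen-1-yl]-2-methyl-6-(triethylsilyloxy)hept-1-en-3-yl acetate | C=C(C)[C@H](CC[C@](C)(O[Si](CC)(CC)CC)[C@H]1CC[C@]2(C)CC(O[Si](C)(C)C(C)(C)C)C(C)=CC[C@@H]12)OC(C)=O | intermediate
23 | (3S,6S)-6-hydroxy-6-[(1S,3aR,8aS)-5-hydroxy-3a,6-dimethyl-1,2,3,3a,4,5,8,8a-octahydroazulen-1-yl]-2-methylhept-1-en-3-yl acetate | C=C(C)[C@H](CC[C@](C)(O)[C@H]1CC[C@]2(C)CC(O)C(C)=CC[C@@H]12)OC(C)=O | intermediate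
24 | (3S,6S)-6-hydroxy-6-[(1S,3aR,8aS)-3a,6-dimethyl-5-oxo-1,2,3,3a,4,5,8,8a-octahydroazulen-1-yl]-2-methylhept-1-en-3-yl acetate (CNP0193642.1) | C=C(C)[C@H](CC[C@](C)(O)[C@H]1CC[C@]2(C)CC(=O)C(C)=CC[C@@H]12)OC(C)=O | target

Total step count: 14. Longest linear sequence: 14 steps (1 to 24; methacrolein 18 enters in step 12).

Steps most likely to fail

Step 12. What may go wrong: incomplete boron–zinc exchange or slow transfer of the hindered alkyl group, so that methacrolein is consumed by unselective background addition and the enantioselectivity at C3′ erodes. The fallback sets out from 17 and returns at 22. Hydroboration–oxidation of 17 (9-BBN; NaOH, H2O2) gives the primary alcohol F1, which is converted into the primary iodide F2 (I2, PPh3, imidazole). Iodine–lithium exchange (t-BuLi, Et2O, −78 °C) and 1,2-addition of the alkyllithium to methacrolein 18 form the same C3′–C4′ bond and give the allylic alcohol F3 as both C3′ epimers. Dess–Martin oxidation gives the isopropenyl ketone F4. Corey–Bakshi–Shibata reduction ((R)-2-methyl-CBS-oxazaborolidine, catecholborane, −78 °C) then sets C3′ by reagent control and gives the S alcohol F5. Acetylation (Ac2O, DMAP, pyridine) gives 22.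

Step 9. What may go wrong: protonation of the C8a carbanion with too little facial preference (cis ring fusion), or equilibration of the enolate during the quench (epimerisation at C1). The fallback sets out from 13 and returns at 15 by way of 14. Hydride is delivered instead of electrons: copper hydride catalysed 1,4-hydrosilylation ([(Ph3P)CuH]6 cat., PhMe2SiH, toluene) adds hydride to C8a from the face opposite the angular methyl group and gives the isolable dimethyl(phenyl)silyl enol ether F6. MeLi (THF, 0 °C) then releases the lithium enolate 14 free of ammonia and alkoxide, and a separate protonation at −78 °C with a hindered proton source (2,6-di-tert-butylphenol) gives 15.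

Step 8. What may go wrong: slow ring closure onto the hindered 1,1-disubstituted olefin beside the bulky silyl ether, with competing isomerisation of the skipped diene by ruthenium hydride species and oligomerisation through the allyl group. The fallback sets out from 12 and returns at 13. The silyl ether is cleaved first (HF·pyridine, THF) to give the allylic alcohol F7, whose free hydroxyl group assists metathesis at the adjacent olefin. Ring-closing metathesis (second-generation Grubbs catalyst, CH2Cl2, 40 °C) gives the bicyclic alcohol F8, and silylation (TBSOTf, 2,6-lutidine) gives 13.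

Further compounds
F1 | step 12 | (3S)-3-[(1S,3aR,8aS)-5-(tert-butyldimethylsilyloxy)-3a,6-dimethyl-1,2,3,3a,4,5,8,8a-octahydroazulen-1-yl]-3-(triethylsilyloxy)butan-1-ol | OCC[C@](C)(O[Si](CC)(CC)CC)[C@H]1CC[C@]2(C)CC(O[Si](C)(C)C(C)(C)C)C(C)=CC[C@@H]12
F2 | step 12 | tert-butyl{[(1S,3aR,8aS)-1-[(2S)-4-iodo-2-(triethylsilyloxy)butan-2-yl]-3a,6-dimethyl-1,2,3,3a,4,5,8,8a-octahydroazulen-5-yl]oxy}dimethylsilane | ICC[C@](C)(O[Si](CC)(CC)CC)[C@H]1CC[C@]2(C)CC(O[Si](C)(C)C(C)(C)C)C(C)=CC[C@@H]12
F3 | step 12 | (6S)-6-[(1S,3aR,8aS)-5-(tert-butyldimethylsilyloxy)-3a,6-dimethyl-1,2,3,3a,4,5,8,8a-octahydroazulen-1-yl]-2-methyl-6-(triethylsilyloxy)hept-1-en-3-ol (both C3′ epimers) | C=C(C)C(O)CC[C@](C)(O[Si](CC)(CC)CC)[C@H]1CC[C@]2(C)CC(O[Si](C)(C)C(C)(C)C)C(C)=CC[C@@H]12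
F4 | step 12 | (6S)-6-[(1S,3aR,8aS)-5-(tert-butyldimethylsilyloxy)-3a,6-dimethyl-1,2,3,3a,4,5,8,8a-octahydroazulen-1-yl]-2-methyl-6-(triethylsilyloxy)hept-1-en-3-one | C=C(C)C(=O)CC[C@](C)(O[Si](CC)(CC)CC)[C@H]1CC[C@]2(C)CC(O[Si](C)(C)C(C)(C)C)C(C)=CC[C@@H]12
F5 | step 12 | (3S,6S)-6-[(1S,3aR,8aS)-5-(tert-butyldimethylsilyloxy)-3a,6-dimethyl-1,2,3,3a,4,5,8,8a-octahydroazulen-1-yl]-2-methyl-6-(triethylsilyloxy)hept-1-en-3-ol | C=C(C)[C@H](CC[C@](C)(O[Si](CC)(CC)CC)[C@H]1CC[C@]2(C)CC(O[Si](C)(C)C(C)(C)C)C(C)=CC[C@@H]12)O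
F6 | step 9 | dimethyl(phenyl)silyl enol ether of 15 (exocyclic C1=C enol ether, C8a R) | CC(O[Si](C)(C)c1ccccc1)=C1CC[C@]2(C)CC(O[Si](C)(C)C(C)(C)C)C(C)=CC[C@@H]12
F7 | step 8 | 1-[(3R)-2-allyl-3-(2-hydroxy-3-methylbut-3-en-1-yl)-3-methylcyclopent-1-en-1-yl]ethan-1-one (both carbinol epimers) | CC(=O)C1=C(CC=C)[C@@](C)(CC(O)C(C)=C)CC1
F8 | step 8 | 1-[(3aR)-5-hydroxy-3a,6-dimethyl-2,3,3a,4,5,8-hexahydroazulen-1-yl]ethan-1-one (both C5 epimers) | CC(=O)C1=C2CC=C(C)C(O)C[C@@]2(C)CC1
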